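The oxolane (O1; C2 pentyl; C3 acyloxy; C4 H2; C5 side chain) is cut into a three-atom piece O1–C5–C4 and a two-atom piece C3–C2. O1–C5–C4 is a terminal epoxide whose CH2 carbon (C4) is made nucleophilic by two-electron reductive opening (polarity reversal); C3–C2 is an α-chloro aldehyde, electrophilic at both carbons. In one flask the C4 carbanion adds to the aldehyde carbon and the liberated C5 oxygen displaces chloride at C2: a reductive [3+2] annulation exploiting the 1,3-relationship of O1 and C4 and the vicinal C3/C2 functionality. Precursors: a MOM-protected threo epoxy alcohol bearing the decenyl chain and (R)-2-chloroheptanal; acylation and deprotection finish the route.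

Key step: step 4

Assumption: enantiopure (2R,3R)-1,2:3,4-diepoxybutane is taken as a purchased material, and lithium 4,4'-di-tert-butylbiphenylide (LiDBB) is a titrated THF stock solution made beforehand from lithium metal and 4,4'-di-tert-butylbiphenyl. C1' denotes the carbinol carbon of the side chain.

Step 1
Reactants: 1 8-bromooct-1-ene; 2 (2R,3R)-1,2:3,4-diepoxybutane
Product: 4 (1R)-1-[(2R)-oxiran-2-yl]dec-9-en-1-ol, via oct-7-en-1-ylmagnesium bromide 3 (not isolated)
Conditions: Mg, THF, rt; then CuI (10 mol %), 2 (1.5 equiv), THF, −30 → 0 °C; aq NH4Cl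
Reagents that add atoms: none
Why: Copper-catalysed Grignard opening of a terminal epoxide (SN2 at the CH2 carbon) touches neither stereocentre of the C2-symmetric diepoxide, and both epoxides of 2 are equivalent, so mono-addition should give the threo epoxy alcohol directly.

Step 2
Reactants: 4 (1R)-1-[(2R)-oxiran-2-yl]dec-9-en-1-ol
Product: 5 (2R)-2-[(1R)-1-(methoxymethoxy)dec-9-en-1-yl]oxirane
Conditions: MOMCl, i-Pr2NEt, CH2Cl2, 0 °C → rt
Reagents that add atoms: chloromethyl methyl ether (MOMCl), COCCl
Why: O-alkylation of the alcohol (MOM ether formation) under amine base leaves the epoxide intact and gives an acetal that carries no group reducible by LiDBB and cannot migrate to a neighbouring alkoxide or carbanion in step 4.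

Step 3
Reactants: 6 heptanal
Product: 7 (2R)-2-chloroheptanal
Conditions: NCS, (2S,5S)-2,5-diphenylpyrrolidine (10 mol %), CH2Cl2, rt; pentane, filtration, used at once
Reagents that add atoms: N-chlorosuccinimide (NCS), O=C1CCC(=O)N1Cl
Why: Enamine catalysis (organocatalytic α-chlorination): NCS should chlorinate the E-enamine of 6 on the face away from the phenyl group on the ring carbon next to the enamine double bond, which for the (2S,5S)-catalyst leads to the (R)-aldehyde, to be confirmed by reduction to (2R)-2-chloroheptan-1-ol before use.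

Step 4
Reactants: 5 (2R)-2-[(1R)-1-(methoxymethoxy)dec-9-en-1-yl]oxirane; 7 (2R)-2-chloroheptanal
Product: 10 (2S,3S,5R)-5-[(1R)-1-(methoxymethoxy)dec-9-en-1-yl]-2-pentyloxolan-3-ol, via dilithio β-lithioalkoxide 8 (not isolated), via anti-chlorodiol 9 (not isolated)
Conditions: lithium 4,4'-di-tert-butylbiphenylide (LiDBB, 2.0 equiv, added to 5 until a green colour just persists), THF, −78 °C; then 7 (1.2 equiv), −78 °C; then AcOH (2.0 equiv), MeOH–H2O, 100 °C, sealed tube
Reagents that add atoms: none
Why: Two single-electron transfers from LiDBB cleave the CH2–O bond of the epoxide (less substituted carbanion, more substituted alkoxide) to give β-lithioalkoxide 8, whose primary carbanion adds to the aldehyde of 7 at −78 °C faster than it loses Li2O; after neutralisation the C5 hydroxyl of chlorodiol 9 displaces chloride in an intramolecular SN2 reaction on heating. The closest known reaction types are the reductive lithiation of epoxides to β-lithioalkoxides with their 1,3-diol-forming addition to aldehydes, and the thermal cyclisation of 4-chloro-1,3-diols to oxolan-3-ols. The oxolane closes in a 5-exo-tet mode. C3 is set in the addition by the α-chloro stereocentre of 7 (polar Felkin–Anh/Cornforth model, nucleophile anti to chlorine, giving the anti chlorohydrin), C2 is set by inversion of the (R)-chloride, and C5 and C1' are carried unchanged from 5. The step needs regioselective epoxide cleavage (secured by the preference for the primary carbanion), addition rather than enolisation of 7 (low temperature, no excess reductant) and closure by the C5 hydroxyl rather than epoxide formation from the C3 hydroxyl (secured by acetate-buffered, non-basic conditions, under which the MOM ether should also survive).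

Step 5
Reactants: 10 (2S,3S,5R)-5-[(1R)-1-(methoxymethoxy)dec-9-en-1-yl]-2-pentyloxolan-3-ol; 11 dodecanoyl chloride
Product: 12 (2S,3S,5R)-5-[(1R)-1-(methoxymethoxy)dec-9-en-1-yl]-2-pentyloxolan-3-yl dodecanoate
Conditions: pyridine, DMAP (cat.), CH2Cl2, 0 °C → rt
Reagents that add atoms: none
Why: Acylation of the only free hydroxyl with an acid chloride under nucleophilic catalysis (DMAP) touches no stereocentre, and the MOM ether keeps the side-chain oxygen masked.

Step 6
Reactants: 12 (2S,3S,5R)-5-[(1R)-1-(methoxymethoxy)dec-9-en-1-yl]-2-pentyloxolan-3-yl dodecanoate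
Product: 13 (2S,3S,5R)-5-[(1R)-1-hydroxydec-9-en-1-yl]-2-pentyloxolan-3-yl dodecanoate (CNP0124067.1)
Conditions: ZnBr2, n-PrSH, CH2Cl2, 0 °C → rt
Reagents that add atoms: none
Why: Lewis acid-assisted thiolysis of the acetal (MOM ether cleavage) takes place at the O–CH2–O carbon under near-neutral conditions, so the secondary laurate, the oxolane and the terminal alkene should be left alone and no stereocentre is involved.

Compound list
1 | 8-bromooct-1-ene | C=CCCCCCCBr | starting material
2 | (2R,3R)-1,2:3,4-diepoxybutane [(2R,2'R)-2,2'-bioxirane] | C1O[C@H]1[C@H]1CO1 | starting material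
3 | oct-7-en-1-ylmagnesium bromide | C=CCCCCCC[Mg]Br | intermediate
4 | (1R)-1-[(2R)-oxiran-2-yl]dec-9-en-1-ol | C=CCCCCCCC[C@@H](O)[C@H]1CO1 | intermediate
5 | (2R)-2-[(1R)-1-(methoxymethoxy)dec-9-en-1-yl]oxirane | C=CCCCCCCC[C@@H](OCOC)[C@H]1CO1 | intermediate
6 | heptanal | CCCCCCC=O | starting material
7 | (2R)-2-chloroheptanal | O=C[C@H](Cl)CCCCC | intermediate
8 | lithium (2R,3R)-1-lithio-3-(methoxymethoxy)dodec-11-en-2-olate | C=CCCCCCCC[C@@H](OCOC)[C@H](O[Li])C[Li] | intermediate
9 | (6R,7S,9R,10R)-6-chloro-10-(methoxymethoxy)nonadec-18-ene-7,9-diol | C=CCCCCCCC[C@@H](OCOC)[C@H](O)C[C@H](O)[C@H](Cl)CCCCC | intermediate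
10 | (2S,3S,5R)-5-[(1R)-1-(methoxymethoxy)dec-9-en-1-yl]-2-pentyloxolan-3-ol | C=CCCCCCCC[C@@H](OCOC)[C@H]1C[C@H](O)[C@H](CCCCC)O1 | intermediate
11 | dodecanoyl chloride | CCCCCCCCCCCC(=O)Cl | starting material
12 | (2S,3S,5R)-5-[(1R)-1-(methoxymethoxy)dec-9-en-1-yl]-2-pentyloxolan-3-yl dodecanoate | C=CCCCCCCC[C@@H](OCOC)[C@H]1C[C@H](OC(=O)CCCCCCCCCCC)[C@H](CCCCC)O1 | intermediate
13 | (2S,3S,5R)-5-[(1R)-1-hydroxydec-9-en-1-yl]-2-pentyloxolan-3-yl dodecanoate | C=CCCCCCCC[C@@H](O)[C@H]1C[C@H](OC(=O)CCCCCCCCCCC)[C@H](CCCCC)O1 | target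

Total step count: 6. Longest linear sequence: 5 steps (steps 1, 2, 4, 5, 6).

Steps most likely to fail

Step 4. The β-lithioalkoxide may deprotonate the α-chloro aldehyde instead of adding to it, or lose Li2O before it is trapped. An unstabilised alkyllithium may also show poor facial selectivity at C3. The fallback sets out from 5 and comes back at 10; it carries the ring oxygen as a ketone so that the C4–C3 bond is made by an aldol reaction. Hydride opening of 5 at the CH2 carbon (LiAlH4, THF, 0 °C) would give (2R,3R)-3-(methoxymethoxy)dodec-11-en-2-ol F1. Dess–Martin oxidation would give the methyl ketone (3R)-3-(methoxymethoxy)dodec-11-en-2-one F2. Its kinetic lithium enolate (LDA, THF, −78 °C) should add to 7 with the same anti preference to give (6R,7S,10R)-6-chloro-7-hydroxy-10-(methoxymethoxy)nonadec-18-en-9-one F3. A 1,3-syn reduction (Et2BOMe, NaBH4, THF–MeOH, −78 °C, Narasaka–Prasad) would re-create the C5 stereocentre and give 9 as an isolated compound, which is heated in MeOH–H2O to close the ring to 10.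

Step 3. Facial selectivity in the enamine chlorination may be lower than needed, or its sense opposite to the steric model, and the aldehyde may racemise on handling. The fallback does not start from 6; it sets out from purchased (2R)-2-aminoheptanoic acid F4 and comes back at 7. Diazotisation in 6 M HCl (NaNO2, 0 °C), which replaces the amino group by chloride with retention through double inversion, would give (2R)-2-chloroheptanoic acid F5. Reduction (LiAlH4, Et2O, 0 °C) would give (2R)-2-chloroheptan-1-ol F6, and Dess–Martin oxidation just before use would give 7.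

Step 6. Acetal cleavage may stall if ZnBr2 is tied up by chelation to the oxolane oxygen, and forcing it with stronger acid risks loss or migration of the laurate. The fallback sets out from 4 and comes back at 13; it uses an acetal with a silicon trigger. Protection of 4 with 2-(trimethylsilyl)ethoxymethyl chloride and i-Pr2NEt would give (2R)-2-[(1R)-1-{[2-(trimethylsilyl)ethoxy]methoxy}dec-9-en-1-yl]oxirane F7. The conditions of step 4 would take it through lithium (2R,3R)-1-lithio-3-{[2-(trimethylsilyl)ethoxy]methoxy}dodec-11-en-2-olate F8 and (6R,7S,9R,10R)-6-chloro-10-{[2-(trimethylsilyl)ethoxy]methoxy}nonadec-18-ene-7,9-diol F9, neither isolated, to (2S,3S,5R)-2-pentyl-5-[(1R)-1-{[2-(trimethylsilyl)ethoxy]methoxy}dec-9-en-1-yl]oxolan-3-ol F10. Acylation as in step 5 would give (2S,3S,5R)-2-pentyl-5-[(1R)-1-{[2-(trimethylsilyl)ethoxy]methoxy}dec-9-en-1-yl]oxolan-3-yl dodecanoate F11. Chelation-assisted cleavage with MgBr2·OEt2 in Et2O–MeNO2 at rt would then give 13.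

Further compounds
F1 | step 4 | (2R,3R)-3-(methoxymethoxy)dodec-11-en-2-ol | C=CCCCCCCC[C@@H](OCOC)[C@H](O)C
F2 | step 4 | (3R)-3-(methoxymethoxy)dodec-11-en-2-one | C=CCCCCCCC[C@@H](OCOC)C(C)=O
F3 | step 4 | (6R,7S,10R)-6-chloro-7-hydroxy-10-(methoxymethoxy)nonadec-18-en-9-one | C=CCCCCCCC[C@@H](OCOC)C(=O)C[C@H](O)[C@H](Cl)CCCCC
F4 | step 3 | (2R)-2-aminoheptanoic acid (purchased) | N[C@H](CCCCC)C(=O)O
F5 | step 3 | (2R)-2-chloroheptanoic acid | OC(=O)[C@H](Cl)CCCCC
F6 | step 3 | (2R)-2-chloroheptan-1-ol | OC[C@H](Cl)CCCCC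
F7 | step 6 | (2R)-2-[(1R)-1-{[2-(trimethylsilyl)ethoxy]methoxy}dec-9-en-1-yl]oxirane | C=CCCCCCCC[C@@H](OCOCC[Si](C)(C)C)[C@H]1CO1
F8 | step 6 | lithium (2R,3R)-1-lithio-3-{[2-(trimethylsilyl)ethoxy]methoxy}dodec-11-en-2-olate | C=CCCCCCCC[C@@H](OCOCC[Si](C)(C)C)[C@H](O[Li])C[Li]
F9 | step 6 | (6R,7S,9R,10R)-6-chloro-10-{[2-(trimethylsilyl)ethoxy]methoxy}nonadec-18-ene-7,9-diol | C=CCCCCCCC[C@@H](OCOCC[Si](C)(C)C)[C@H](O)C[C@H](O)[C@H](Cl)CCCCC
F10 | step 6 | (2S,3S,5R)-2-pentyl-5-[(1R)-1-{[2-(trimethylsilyl)ethoxy]methoxy}dec-9-en-1-yl]oxolan-3-ol | C=CCCCCCCC[C@@H](OCOCC[Si](C)(C)C)[C@H]1C[C@H](O)[C@H](CCCCC)O1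
F11 | step 6 | (2S,3S,5R)-2-pentyl-5-[(1R)-1-{[2-(trimethylsilyl)ethoxy]methoxy}dec-9-en-1-yl]oxolan-3-yl dodecanoate | C=CCCCCCCC[C@@H](OCOCC[Si](C)(C)C)[C@H]1C[C@H](OC(=O)CCCCCCCCCCC)[C@H](CCCCC)O1
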